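**Retrosynthetic overview**

1. The target comes from hydroperoxy endoperoxide 26 by hydroperoxide reduction and dehydration. 26 comes from tertiary hydroperoxide 25 by a radical-chain peroxyl cyclisation under O2. The strategy rests on the O–O bridge that joins the methyl-bearing quaternary C5 to the CH carbon C2, 1,4 across the six-membered ring of the bicyclo[4.2.0]octane; in 25, C2 is the unsubstituted end of the C2=C3(CH3) ring alkene.
2. 25 comes from C5 carboxylic acid 23 by decarboxylative oxygenation. The C5 radical takes up O2 on the convex face, and no cation is generated next to the cyclobutane.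
3. The methoxypyranone is built on the endo aldehyde 16 with the dianion of methyl 2-methyl-3-oxopentanoate. The C8 and C7 methyl groups come from two exo-face alkylations.
4. Cyclobutanone 12 comes from an auxiliary-controlled keteniminium [2+2] cycloaddition to cyclohexadiene ester 7. Diene 7 comes from a Diels–Alder reaction and elimination starting from (E)-2-methylpent-2-enal and a methacrylate.
5. Ring order: cyclohexadiene, then cyclobutanone (bicyclo[4.2.0]octene), then pyranone, then 1,2-dioxane (key step).

Key step: step 17

Remark: in step 6 whichever antipode of the pyrrolidine amide induces the (1S,6S) ring fusion is used.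
Remark: locants follow bicyclo[4.2.0]octane numbering (C1 and C6 ring fusion, C7 and C8 cyclobutane); "exo" is the convex face carrying 1-CH3 and 6-H. Compounds 11–16 and 19–24 are carried as mixtures of C5 epimers (left undefined in the SMILES), because step 16 turns C5 into a planar radical.

**Route**

Step 1
Reactants: 1 methacryloyl chloride; 2 2-(trimethylsilyl)ethanol
Product: 3 2-(trimethylsilyl)ethyl methacrylate
Conditions: Et3N, DMAP (cat.), CH2Cl2, 0 °C → rt
Reagents that add atoms: none
Why: Acylation of the alcohol by the acid chloride gives a fluoride-labile ester that should survive the later bases, ylide, oxidant and methylating agents.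

Step 2
Reactants: 4 (E)-2-methylpent-2-enal
Product: 5 (1E,3E)-1-[(tert-butyldimethylsilyl)oxy]-2-methylpenta-1,3-diene
Conditions: TBSOTf, Et3N, Et2O, 0 °C → rt
Reagents that add atoms: tert-butyldimethylsilyl trifluoromethanesulfonate, CC(C)(C)[Si](C)(C)OS(=O)(=O)C(F)(F)F
Why: Soft enolisation (O-silylation, then γ-deprotonation by the amine) gives the silyl dienol ether, and the s-trans enal should lead to the (1E) isomer that can reach the s-cis diene conformation.

Step 3
Reactants: 5 (1E,3E)-1-[(tert-butyldimethylsilyl)oxy]-2-methylpenta-1,3-diene; 3 2-(trimethylsilyl)ethyl methacrylate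
Product: 6 2-(trimethylsilyl)ethyl 2-[(tert-butyldimethylsilyl)oxy]-1,3,5-trimethylcyclohex-3-ene-1-carboxylate (racemic mixture of diastereomers)
Conditions: PhMe, BHT (cat.), 130 °C, sealed tube
Reagents that add atoms: none
Why: Thermal Diels–Alder reaction in which the 1-silyloxy donor should direct the methyl-bearing diene terminus onto the CH2 of the methacrylate ("ortho" adduct), so that the quaternary ester carbon sits next to the silyloxy carbon; every stereocentre except the quaternary one is removed in step 4.

Step 4
Reactants: 6 2-(trimethylsilyl)ethyl 2-[(tert-butyldimethylsilyl)oxy]-1,3,5-trimethylcyclohex-3-ene-1-carboxylate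
Product: 7 2-(trimethylsilyl)ethyl 1,3,5-trimethylcyclohexa-2,4-diene-1-carboxylate (racemic)
Conditions: TsOH·H2O (cat.), PhH, 50 °C
Reagents that add atoms: none
Why: Acid-promoted 1,4-elimination of silanol through the allyl cation, with proton loss from the methyl-bearing CH, should give the conjugated ring diene, which cannot aromatise because C1 is quaternary.

Step 5
Reactants: 8 trans-2,5-dimethylpyrrolidine
Product: 9 1-(trans-2,5-dimethylpyrrolidin-1-yl)ethan-1-one
Conditions: Ac2O, Et3N, CH2Cl2, 0 °C → rt
Reagents that add atoms: acetic anhydride, CC(=O)OC(C)=O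
Why: N-Acetylation of the C2-symmetric amine gives the tertiary amide that serves as a chiral ketene equivalent.

Step 6
Reactants: 9 1-(trans-2,5-dimethylpyrrolidin-1-yl)ethan-1-one (the enantiomer that gives the (1S,6S)-ketone); 7 2-(trimethylsilyl)ethyl 1,3,5-trimethylcyclohexa-2,4-diene-1-carboxylate
Product: 12 2-(trimethylsilyl)ethyl (1S,6S)-1,3,5-trimethyl-7-oxobicyclo[4.2.0]oct-2-ene-5-carboxylate (cis-fused; C5 epimers), via keteniminium triflate 10 (not isolated), via cyclobutaniminium triflate 11 (not isolated)
Conditions: Tf2O, 2,4,6-collidine, ClCH2CH2Cl, −20 → 60 °C; then aq. NaHCO3, rt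
Reagents that add atoms: water, O
Why: Keteniminium–diene [2+2] cycloaddition in which the electrophilic central carbon should bond to the unsubstituted diene terminus C2 of 7 (allyl cation flanked by two methyl-bearing carbons) and the CH2 should close onto C3, so that the carbonyl lies next to the ring-fusion CH and the C4=C5 alkene of 7 survives; the cis fusion is inherent and its absolute sense is set by the C2-symmetric auxiliary, which should override the weak facial bias of the C1 substituents of racemic 7.

Step 7
Reactants: 12 2-(trimethylsilyl)ethyl (1S,6S)-1,3,5-trimethyl-7-oxobicyclo[4.2.0]oct-2-ene-5-carboxylate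
Product: 13 2-(trimethylsilyl)ethyl 1,3,5,8-tetramethyl-7-oxobicyclo[4.2.0]oct-2-ene-5-carboxylate (8-methyl exo, cis to the 1-methyl)
Conditions: LDA, THF, −78 °C; MeI, −78 → −40 °C
Reagents that add atoms: iodomethane, CI
Why: Kinetic enolate alkylation in which LDA should deprotonate the C8 methylene and not the ring-fusion CH, and iodomethane should approach from the convex exo face of the cis-fused bicycle, placing the 8-methyl cis to the 1-methyl.

Step 8
Reactants: 13 2-(trimethylsilyl)ethyl 1,3,5,8-tetramethyl-7-oxobicyclo[4.2.0]oct-2-ene-5-carboxylate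
Product: 14 2-(trimethylsilyl)ethyl 7-(methoxymethylidene)-1,3,5,8-tetramethylbicyclo[4.2.0]oct-2-ene-5-carboxylate (E/Z mixture)
Conditions: Ph3P+CH2OMe Cl−, KHMDS, THF, 0 °C → rt
Reagents that add atoms: (methoxymethyl)triphenylphosphonium chloride, COC[P+](c1ccccc1)(c1ccccc1)c1ccccc1.[Cl-]
Why: Wittig methoxymethylenation adds the one carbon needed at C7; addition to the strained, electrophilic cyclobutanone should be faster than enolisation.

Step 9
Reactants: 14 2-(trimethylsilyl)ethyl 7-(methoxymethylidene)-1,3,5,8-tetramethylbicyclo[4.2.0]oct-2-ene-5-carboxylate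
Product: 15 2-(trimethylsilyl)ethyl 7-formyl-1,3,5,8-tetramethylbicyclo[4.2.0]oct-2-ene-5-carboxylate (C7 epimers)
Conditions: 2 M HCl, THF, rt
Reagents that add atoms: water, O
Why: Acid hydrolysis of the enol ether gives the aldehyde; the C7 configuration does not matter because step 10 planarises it.

Step 10
Reactants: 15 2-(trimethylsilyl)ethyl 7-formyl-1,3,5,8-tetramethylbicyclo[4.2.0]oct-2-ene-5-carboxylate
Product: 16 2-(trimethylsilyl)ethyl 7-formyl-1,3,5,7,8-pentamethylbicyclo[4.2.0]oct-2-ene-5-carboxylate (7-methyl exo, formyl endo)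
Conditions: KHMDS, THF, −78 °C; MeI, −78 → 0 °C
Reagents that add atoms: iodomethane, CI
Why: C-Alkylation of the potassium enolate of the α-branched aldehyde, in which iodomethane should attack C7 from the exo face because the endo face is screened by C5 and its substituents, giving the quaternary centre with methyl exo and formyl endo.

Step 11
Reactants: 16 2-(trimethylsilyl)ethyl 7-formyl-1,3,5,7,8-pentamethylbicyclo[4.2.0]oct-2-ene-5-carboxylate; 17 methyl 2-methyl-3-oxopentanoate
Product: 19 methyl 5-hydroxy-2,4-dimethyl-3-oxo-5-(bicyclooctenyl)pentanoate, i.e. the aldol adduct at the formyl carbon of 16 (mixture of diastereomers), via ketoester dianion 18 (not isolated)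
Conditions: NaH then n-BuLi, THF, 0 °C; add 16, −78 → 0 °C; aq. NH4Cl
Reagents that add atoms: none
Why: Aldol addition of the γ-carbon of the β-keto ester dianion to the aldehyde; the new carbinol and methine centres are removed in steps 12 and 13.

Step 12
Reactants: 19 aldol adduct
Product: 20 methyl 2,4-dimethyl-3,5-dioxo-5-(bicyclooctenyl)pentanoate (β,δ-diketo ester)
Conditions: Dess–Martin periodinane, NaHCO3, CH2Cl2, rt
Reagents that add atoms: none
Why: Dess–Martin oxidation of the secondary alcohol gives the triketide without touching the ring alkene or the silyl ester.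

Step 13
Reactants: 20 β,δ-diketo ester
Product: 21 2-(trimethylsilyl)ethyl 7-(4-hydroxy-3,5-dimethyl-2-oxo-2H-pyran-6-yl)-1,3,5,7,8-pentamethylbicyclo[4.2.0]oct-2-ene-5-carboxylate
Conditions: DBU, PhH, 60 °C
Reagents that add atoms: none
Why: Base-mediated enolisation and lactonisation of the triketide with loss of methanol should give the 4-hydroxy-2-pyranone.

Step 14
Reactants: 21 hydroxy-2-pyranone
Product: 22 2-(trimethylsilyl)ethyl 7-(6-methoxy-3,5-dimethyl-4-oxo-4H-pyran-2-yl)-1,3,5,7,8-pentamethylbicyclo[4.2.0]oct-2-ene-5-carboxylate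
Conditions: MeOTf, CH2Cl2, rt; aq. NaHCO3
Reagents that add atoms: methyl trifluoromethanesulfonate, COS(=O)(=O)C(F)(F)F
Why: O-Methylation by a hard methylating agent should take place at the lactone carbonyl oxygen and, after loss of a proton, give the 2-methoxy-4-pyranone.

Step 15
Reactants: 22 methoxypyranone silyl ester
Product: 23 7-(6-methoxy-3,5-dimethyl-4-oxo-4H-pyran-2-yl)-1,3,5,7,8-pentamethylbicyclo[4.2.0]oct-2-ene-5-carboxylic acid
Conditions: TBAF, THF, 0 °C → rt; dilute HCl (pH 3)
Reagents that add atoms: none
Why: Fluoride attack at silicon triggers β-elimination of ethene and should free the hindered acid without attack at the ester carbonyl or the methoxypyranone.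

Step 16
Reactants: 23 C5 carboxylic acid
Product: 25 2-[5-hydroperoxy-1,3,5,7,8-pentamethylbicyclo[4.2.0]oct-2-en-7-yl]-6-methoxy-3,5-dimethyl-4H-pyran-4-one (5-OOH on the face opposite the cyclobutane; pyranonyl endo; 7- and 8-methyl exo), via thiohydroxamate ester 24 (not isolated)
Conditions: 1-hydroxypyridine-2(1H)-thione, DCC, DMAP (cat.), CH2Cl2, dark, rt; then t-BuSH (excess), O2, hν (tungsten lamp), PhMe, 0 °C
Reagents that add atoms: dioxygen, O=O
Why: Barton decarboxylation under oxygen, in which the tertiary C5 radical should take up O2 on the convex face (away from the cyclobutane and its endo pyranone) and the peroxyl radical is reduced by the thiol, so that both C5 epimers converge on one hydroperoxide and no cation arises at this cyclobutylcarbinyl position.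

Step 17
Reactants: 25 tertiary homoallylic hydroperoxide
Product: 26 2-[2,5-epidioxy-3-hydroperoxy-1,3,5,7,8-pentamethylbicyclo[4.2.0]octan-7-yl]-6-methoxy-3,5-dimethyl-4H-pyran-4-one (epidioxy bridge opposite the cyclobutane; 3-OOH on the side of the bridge)
Conditions: di-tert-butyl peroxyoxalate (0.2 equiv), O2 (1 atm), PhH, 25 °C
Reagents that add atoms: dioxygen, O=O
Why: tert-Butoxyl radicals from the initiator abstract the OO–H hydrogen, the C5 peroxyl radical adds across the ring to C2 (the unsubstituted carbon of the C2=C3 alkene), and the tertiary C3 radical is trapped by O2 and then takes hydrogen from another molecule of 25, which carries the chain. The closest known reaction type is the radical-chain cyclisation of unsaturated hydroperoxides under oxygen to hydroperoxy-substituted cyclic peroxides, as in thiol–olefin co-oxygenation routes to bridged 1,2-dioxanes. The one new O–C bond closes the 1,2-dioxane ring O–O–C2–C1–C6–C5 in a 6-exo-trig mode (6-endo if counted through C4–C3) and so completes the 2,3-dioxabicyclo[2.2.2]octane. The C2 configuration is fixed by C5, because the bridge can only form on the face that carries the peroxyl group; the C3 hydroperoxide is expected on the side of the new bridge, away from the cyclobutane, and this centre is removed in step 19. The step needs attack at C2 in preference to five-membered closure at C3; the methyl group on C3 secures this by making C2 the less hindered terminus and the resulting radical tertiary, and the [2.2.2] bicycle is less strained than the [2.2.1] alternative. Oxygen saturation should keep O2 capture of the C3 radical faster than its attack on the new O–O bond.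

Step 18
Reactants: 26 hydroperoxy endoperoxide
Product: 27 2-[2,5-epidioxy-3-hydroxy-1,3,5,7,8-pentamethylbicyclo[4.2.0]octan-7-yl]-6-methoxy-3,5-dimethyl-4H-pyran-4-one
Conditions: PPh3, CH2Cl2, 0 °C
Reagents that add atoms: none
Why: Triphenylphosphine reduces hydroperoxides far faster than dialkyl peroxides, so the tertiary alcohol should form with the peroxide bridge intact and the carbinol configuration retained.

Step 19
Reactants: 27 hydroxy endoperoxide
Product: 28 2-[2,5-epidioxy-1,3,5,7,8-pentamethylbicyclo[4.2.0]oct-3-en-7-yl]-6-methoxy-3,5-dimethyl-4H-pyran-4-one (CNP0183511.1)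
Conditions: Burgess reagent, PhH, 50 °C
Reagents that add atoms: none
Why: Syn-elimination through the Burgess sulfamate ester, in which the C4 hydrogen eclipsed with the C3 oxygen in the rigid bicycle should be removed to give the ring trisubstituted alkene (the bridgehead C2–H cannot be lost), under conditions free of bases that would open the peroxide.

**Compound list**

1 | methacryloyl chloride | CC(=C)C(Cl)=O | starting material
2 | 2-(trimethylsilyl)ethanol | C[Si](C)(C)CCO | starting material
3 | 2-(trimethylsilyl)ethyl methacrylate | CC(=C)C(=O)OCC[Si](C)(C)C | intermediate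
4 | (E)-2-methylpent-2-enal | CC/C=C(\C)C=O | starting material
5 | (1E,3E)-1-[(tert-butyldimethylsilyl)oxy]-2-methylpenta-1,3-diene | C/C=C/C(/C)=C/O[Si](C)(C)C(C)(C)C | intermediate
6 | 2-(trimethylsilyl)ethyl 2-[(tert-butyldimethylsilyl)oxy]-1,3,5-trimethylcyclohex-3-ene-1-carboxylate (racemic, diastereomer mixture) | CC1C=C(C)C(O[Si](C)(C)C(C)(C)C)C(C)(C(=O)OCC[Si](C)(C)C)C1 | intermediate
7 | 2-(trimethylsilyl)ethyl 1,3,5-trimethylcyclohexa-2,4-diene-1-carboxylate (racemic) | CC1=CC(C)=CC(C)(C(=O)OCC[Si](C)(C)C)C1 | intermediate
8 | trans-2,5-dimethylpyrrolidine (one enantiomer; pyrrolidine stereocentres left unspecified in the SMILES of 8–11) | CC1CCC(C)N1 | starting material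
9 | 1-(trans-2,5-dimethylpyrrolidin-1-yl)ethan-1-one | CC1CCC(C)N1C(C)=O | intermediate
10 | N-ethenylidene-trans-2,5-dimethylpyrrolidinium triflate (keteniminium triflate) | CC1CCC(C)[N+]1=C=C.[O-]S(=O)(=O)C(F)(F)F | intermediate
11 | cyclobutaniminium triflate of 12 with the auxiliary (C5 epimers) | CC3CCC(C)[N+]3=C1C[C@@]2(C)C=C(C)CC(C)(C(=O)OCC[Si](C)(C)C)[C@@H]12.[O-]S(=O)(=O)C(F)(F)F | intermediate
12 | 2-(trimethylsilyl)ethyl (1S,6S)-1,3,5-trimethyl-7-oxobicyclo[4.2.0]oct-2-ene-5-carboxylate (cis-fused, C5 epimers) | O=C1C[C@@]2(C)C=C(C)CC(C)(C(=O)OCC[Si](C)(C)C)[C@@H]12 | intermediate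
13 | 8-exo-methyl ketone: 2-(trimethylsilyl)ethyl 1,3,5,8-tetramethyl-7-oxobicyclo[4.2.0]oct-2-ene-5-carboxylate (8-CH3 cis to 1-CH3) | O=C1[C@H](C)[C@@]2(C)C=C(C)CC(C)(C(=O)OCC[Si](C)(C)C)[C@@H]12 | intermediate
14 | 7-(methoxymethylidene) enol ether (E/Z) | COC=C1[C@H](C)[C@@]2(C)C=C(C)CC(C)(C(=O)OCC[Si](C)(C)C)[C@@H]12 | intermediate
15 | 7-formyl-1,3,5,8-tetramethyl ester (C7 epimers) | O=CC1[C@H](C)[C@@]2(C)C=C(C)CC(C)(C(=O)OCC[Si](C)(C)C)[C@@H]12 | intermediate
16 | 7-endo-formyl-1,3,5,7,8-pentamethyl ester (7-CH3 and 8-CH3 exo) | O=C[C@@]1(C)[C@H](C)[C@@]2(C)C=C(C)CC(C)(C(=O)OCC[Si](C)(C)C)[C@@H]12 | intermediate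
17 | methyl 2-methyl-3-oxopentanoate | CCC(=O)C(C)C(=O)OC | starting material
18 | sodium lithium dianion of methyl 2-methyl-3-oxopentanoate | [Na+].[Li+].C[CH-]C(=O)[C-](C)C(=O)OC | intermediate
19 | aldol adduct (β-hydroxy-δ-keto ester, diastereomer mixture) | COC(=O)C(C)C(=O)C(C)C(O)[C@@]1(C)[C@H](C)[C@@]2(C)C=C(C)CC(C)(C(=O)OCC[Si](C)(C)C)[C@@H]12 | intermediate
20 | β,δ-diketo ester | COC(=O)C(C)C(=O)C(C)C(=O)[C@@]1(C)[C@H](C)[C@@]2(C)C=C(C)CC(C)(C(=O)OCC[Si](C)(C)C)[C@@H]12 | intermediate
21 | 4-hydroxy-3,5-dimethyl-2-pyranon-6-yl silyl ester | Cc1c(O)c(C)c([C@@]2(C)[C@H](C)[C@@]3(C)C=C(C)CC(C)(C(=O)OCC[Si](C)(C)C)[C@@H]23)oc1=O | intermediate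
22 | 6-methoxy-3,5-dimethyl-4-pyranon-2-yl silyl ester | COc1oc([C@@]2(C)[C@H](C)[C@@]3(C)C=C(C)CC(C)(C(=O)OCC[Si](C)(C)C)[C@@H]23)c(C)c(=O)c1C | intermediate
23 | methoxypyranonyl C5 carboxylic acid | COc1oc([C@@]2(C)[C@H](C)[C@@]3(C)C=C(C)CC(C)(C(=O)O)[C@@H]23)c(C)c(=O)c1C | intermediate
24 | 2-thioxopyridin-1(2H)-yl ester of 23 (thiohydroxamate ester) | COc1oc([C@@]2(C)[C@H](C)[C@@]3(C)C=C(C)CC(C)(C(=O)ON4C=CC=CC4=S)[C@@H]23)c(C)c(=O)c1C | intermediate
25 | tertiary hydroperoxide (key-step precursor) | COc1oc([C@@]2(C)[C@H](C)[C@@]3(C)C=C(C)C[C@](C)(OO)[C@@H]23)c(C)c(=O)c1C | intermediate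
26 | hydroperoxy 2,3-dioxabicyclo[2.2.2]octane (key-step product) | COc1oc([C@@]2(C)[C@H](C)[C@@]3(C)[C@@H]4OO[C@@](C)(C[C@@]4(C)OO)[C@@H]23)c(C)c(=O)c1C | intermediate
27 | hydroxy 2,3-dioxabicyclo[2.2.2]octane | COc1oc([C@@]2(C)[C@H](C)[C@@]3(C)[C@@H]4OO[C@@](C)(C[C@@]4(C)O)[C@@H]23)c(C)c(=O)c1C | intermediate
28 | CNP0183511.1 | COc1oc([C@@]2(C)[C@H](C)[C@@]3(C)[C@@H]4OO[C@@](C)(C=C4C)[C@@H]23)c(C)c(=O)c1C | target

**Step count**

Total steps: 19. Longest linear sequence: 17 (steps 2–4 and 6–19).

**Steps most likely to fail**

Step 6. The auxiliary may not discriminate the diene faces well enough, and the unsubstituted keteniminium ion may self-condense, so the ring fusion could form with low enantiomeric purity or in low yield. Fallback: setting out from diene 7, dichloroketene (from trichloroacetyl chloride and zinc–copper couple in ether) should add with the same regiochemistry to give the racemic 8,8-dichlorocyclobutanone F1. Zinc in acetic acid should remove both chlorines to give the racemic ketone F2. Its enantiomers are separated on a chiral stationary phase, each C5 epimer pair in the same way, and the unwanted (1R,6R) antipode F3 is set aside. The route is rejoined at 12.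

Step 17. Hydrogen transfer from the hindered tertiary hydroperoxide may be too slow to sustain the chain, so that peroxyl radicals terminate or the C3 radical attacks the new O–O bond before oxygen traps it. Fallback: setting out from acid 23, the thiohydroxamate ester 24 is photolysed under oxygen at high dilution with slow addition of tert-butyl thiol. The C5 peroxyl radical then forms by decarboxylative oxygen capture and should cyclise before it meets the thiol. The thiol quenches the second peroxyl radical and carries the chain, as in a thiol–olefin co-oxygenation. This forms no compound outside the list (F0), and the route is rejoined at 26.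

Step 19. Proton loss from the C3 methyl group may compete with loss of the C4 ring hydrogen, giving the exocyclic alkene. Fallback: setting out from alcohol 27, the dehydration is run under equilibrating E1 conditions (catalytic TsOH, benzene, molecular sieves, rt). The exocyclic methylene isomer F4 formed alongside should return through the common tertiary cation to the more substituted ring alkene, and the route is rejoined at 28.

**Further compounds**

F1 | step 6 | racemic 2-(trimethylsilyl)ethyl 8,8-dichloro-1,3,5-trimethyl-7-oxobicyclo[4.2.0]oct-2-ene-5-carboxylate (cis-fused) | O=C1C(Cl)(Cl)C2(C)C=C(C)CC(C)(C(=O)OCC[Si](C)(C)C)C12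
F2 | step 6 | racemic 2-(trimethylsilyl)ethyl 1,3,5-trimethyl-7-oxobicyclo[4.2.0]oct-2-ene-5-carboxylate (cis-fused) | O=C1CC2(C)C=C(C)CC(C)(C(=O)OCC[Si](C)(C)C)C12
F3 | step 6 | 2-(trimethylsilyl)ethyl (1R,6R)-1,3,5-trimethyl-7-oxobicyclo[4.2.0]oct-2-ene-5-carboxylate (antipode of 12) | O=C1C[C@]2(C)C=C(C)CC(C)(C(=O)OCC[Si](C)(C)C)[C@H]12
F0 | step 17 | none | none
F4 | step 19 | 3-methylidene isomer of 28 (exocyclic alkene) | COc1oc([C@@]2(C)[C@H](C)[C@@]3(C)[C@@H]4OO[C@@](C)(CC4=C)[C@@H]23)c(C)c(=O)c1C
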